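Time moves the starting complex very little after the first sample: the cedar run reads 46.2% at 0.500 min and 47.0% at 3.00 min, and the birch run, 2.97 times as concentrated, reads 46.9% and 46.7%. This flat line is taken to mean that exchange stops when the incoming ligand is consumed, so the incoming ligand, charged at less than the two equivalents a complex can take, is read as the limiting reagent.

| setting | cedar | birch | grey | teal |
|---|---|---|---|---|
| starting complex | 0.074 M | 0.22 M | 0.11 M | 0.11 M |
| incoming ligand | 0.90 equiv | 0.90 equiv | 1.20 equiv | 0.900 equiv |
| remark | run made earlier | run made earlier |  |  |
| time |  |  | 5.0 min | 5.0 min |

| run | time / min | starting complex / % | over-reaction product / % | side product / % | complex with one exchanged / % | complex with two exchanged / % |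
|---|---|---|---|---|---|---|
| cedar | 0.500 | 46.2 | 16.7 | 1.7 | 16.1 | 20.2 |
| cedar | 1.00 | 47.8 | 27.5 | 4.5 | 14.1 | 9.8 |
| cedar | 1.50 | 46.0 | 31.8 | 5.8 | 11.0 | 4.5 |
| cedar | 2.00 | 46.2 | 33.1 | 7.7 | 10.3 | 2.5 |
| cedar | 2.50 | 46.9 | 34.6 | 8.8 | 8.0 | 1.9 |
| cedar | 3.00 | 47.0 | 35.0 | 10.4 | 7.1 | 0 |
| birch | 0.500 | 46.9 | 17.3 | 3.5 | 14.1 | 19.3 |
| birch | 1.00 | 46.8 | 28.2 | 3.4 | 11.4 | 9.5 |
| birch | 1.50 | 47.1 | 32.5 | 5.0 | 9.8 | 4.5 |
| birch | 2.00 | 47.2 | 34.4 | 6.5 | 9.6 | 2.4 |
| birch | 2.50 | 48.3 | 36.3 | 7.9 | 8.1 | 1.5 |
| birch | 3.00 | 46.7 | 36.7 | 9.3 | 6.2 | 0 |

(standard deviation of a reading: 0.5 percentage points)

- which of these there is most of at the end, counted by the starting complex in it, grey (complex with one exchanged / starting complex / over-reaction product / side product)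
- which of these there is most of at the end, counted by the starting complex in it, teal (complex with one exchanged / starting complex / over-reaction product / side product)
- how much there is at the end of the one of these that leads, in percent of the starting complex charged: grey
- how much there is at the end of the one of these that leads, in percent of the starting complex charged: teal

- on the list of suspects stand: complex with one exchanged -> side product; complex with two exchanged -> over-reaction product; starting complex + incoming ligand <-> leaving ligand + complex with one exchanged; complex with one exchanged + incoming ligand <-> leaving ligand + complex with two exchanged; leaving ligand -> by-product carried off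

Count the ligand. The one-exchanged family (complex with one exchanged plus side product) carries one, and the two-exchanged family (complex with two exchanged plus over-reaction product) carries two:

one-exchanged family + 2 × two-exchanged family = equivalents charged
starting complex + one-exchanged family + two-exchanged family = 1
two-exchanged family − starting complex = equivalents charged − 1

That gives 20 percentage points for grey and −10 points for teal. This is the ligand gap: the two-exchanged family minus the starting complex, in percent of the starting complex charged, once the incoming ligand is consumed.

The objection is that the last readings should show −10 points. Birch gives −10 points, but cedar gives −12 points, so a doubt of about two points remains.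

Does the end state arrive in time? The cedar complex with two exchanged falls at 1.45 min⁻¹, a half-life of 0.478 min, far shorter than 5.0 min. The two-exchanged family therefore counts as over-reaction product at the end.

The gap still needs a second relation. The last readings average 46.9% starting complex, 16.5% one-exchanged family and 35.9% two-exchanged family. Holding that split fixed gives grey 48.8% over-reaction product. But that split was read at 0.90 equiv, and a larger charge need not divide the same way. An apparent selectivity factor κ, a number chosen so that the formula below matches the split in the readings, serves better:

one-exchanged family = (m − m^κ)/(κ − 1), with m the starting complex left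

Two passes on the readings give κ = 3.84, then 3.51. With the gap, this puts grey at 33.7% starting complex and 53.7% over-reaction product. Teal comes to 46.9% starting complex and 36.9% over-reaction product.

The forecast, reading “second exchange about 3.5 times faster than the first”, gives grey over-reaction product at 53.5% (50.5% to 56.5%) and teal starting complex at 47% (45.8% to 48.2%).

The flask gives grey over-reaction product at 52.4% and teal starting complex at 46.6%.

    complex with one exchanged → side product (k = 0.00480 s⁻¹)
    complex with two exchanged → over-reaction product (k = 0.0240 s⁻¹)
    starting complex + incoming ligand ⇌ leaving ligand + complex with one exchanged (K = 0.720, k = 5.20 L mol⁻¹ s⁻¹)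
    complex with one exchanged + incoming ligand ⇌ leaving ligand + complex with two exchanged (K = 5.10, k = 13.0 L mol⁻¹ s⁻¹)
    leaving ligand → by-product carried off (k = 0.470 s⁻¹)

In grey, over-reaction product stands 20 points from starting complex, against the gap of 20 points, with incoming ligand at 0%. The neighbour is grey with 0.480 equiv of incoming ligand. Its gap is −52 points, and the same κ gives 66.7% starting complex and 14.7% over-reaction product. That flask ends with incoming ligand at 0%, starting complex at 67.7% and over-reaction product at 15.7%.

The readings were generated by integration for substances that don't exist; the scatter is artificial.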